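Amounts first: I count each flask in fractions of its own charge of starting material.

| flask | starting material | coupling partner | target | time |
|---|---|---|---|---|
| amber | 0.150 M | 0.120 M |  |  |
| grey | 0.0750 M | 0.120 M |  |  |
| teal | 0.150 M | 0.240 M |  |  |
| red | 0.150 M | 0.120 M | 0.0750 M | 58 min |

- amber run (time / min: [starting material] / M): 12: 0.1026; 23: 0.0731; 35: 0.0568; 46: 0.0449; 58: 0.0359
- grey run (time / min: [starting material] / M): 12: 0.0505; 23: 0.0358; 35: 0.0268; 46: 0.0207; 58: 0.0155
- teal run (time / min: [starting material] / M): 12: 0.0894; 23: 0.0593; 35: 0.0411; 46: 0.0293; 58: 0.0237

(readings scatter by 8 × 10⁻⁴ M)

- Overall: starting material + coupling partner -> target.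
- Constant volume, constant temperature.
- What is held in complexes is read along with the free species.
- An order is taken over about fifteen percent of the charge, up and down.

- apparent order in [starting material] of the starting rate, round the charge of the amber run (the rate where two percent of its starting material have turned into target) (one fixed amount of target, the same in the runs compared)
- apparent order in [coupling partner] of the starting rate, round the charge of the amber run (the rate where two percent of its starting material have turned into target)
- starting material in the red run at 58 min, as a share of the starting material charged

Does the fraction lost depend on the charge? After 12 min, the amber run keeps 68.4 % and the grey run 67.3 %. Their loss constants, 0.0316 min⁻¹ and 0.0330 min⁻¹, stand in a ratio of 1.04. So I take the order in starting material as near 1.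

Does the coupling partner carry that loss? Doubling it in the teal run gives only 0.0431 min⁻¹. I assume the target rate is first order in partner, so I take its order as 1. The amber term is then the teal excess over amber, and the remainder is a drain of 0.0202 min⁻¹. Over 58 min, that drain by itself leaves the drain share, the fraction of the charge surviving a partner-free loss: 31.0 %.

What does added target change? The amber run ends at 23.9 %, so partner's net pull multiplies the drain share by 0.771. Amber's last slope, 0.0186 min⁻¹, is close to the drain, so I read that pull as nearly gone there. By my split, target then stands to starting material at 1.15. The red run starts at 0.500, and I expect it to reach amber's ratio early. I give it a quarter of amber's pull, in the exponent, which leaves 29.1 % in the red run.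

The forecast gives 0.97, 0.38 and 27 %, and reads “suggesting mild target inhibition”.

The flask gives 1.0, 0.76 and 29.2 %, so the order in partner lies below my 1.

    starting material + coupling partner ⇌ target (0.2736 L mol⁻¹ min⁻¹, 0.006360 min⁻¹)
    starting material → decomposed substrate (0.01482 min⁻¹)
    2 coupling partner ⇌ idle reagent dimer, settled at all times (4.430 L mol⁻¹)

The red run ends 1.8 percentage points under my drain share of 31.0 %. The step to decomposed substrate deepens the loss in that flask. The same red run without that step keeps 61.8 % instead of 29.2 %, a difference of 33 points.

Readings and results are simulated from invented constants; the scatter is artificial.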